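A direct plan would alkylate 3-ethoxycyclohexenone, transpose it to the racemic enone A1 and close ring A onto ring B by an amine-catalysed intramolecular Michael addition (C4–C5) to the cis-decalindione A2.
Functional-group steps would then lead to an 8,9-epoxy-7-ketone that takes up the C11–C13 alkenyllithium; epoxide isomerization, dehydrogenation and acetylation would give the 3β-alcohol A3, which is esterified with inversion.
Its weakest steps would be:
(a) the Michael ring closure: a β,β-disubstituted enone must be attacked to form quaternary C5 next to C4 while a dynamic kinetic resolution through a dienamine sets the absolute configuration, a combination without precedent on which everything rests;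
(b) the stretch from A2 to the epoxy ketone (ketalization, reduction, silylation, deketalization, two dehydrogenations, reduction, epoxidation, oxidation): nine operations that form no skeletal bond;
(c) the final Mitsunobu inversion at C3, an allylic centre at the end of the cross-ring dienone beside a free tertiary ketol, where SN2′ attack and elimination compete and a stereocentre is corrected in the last step.

**Retrosynthetic overview**
The dienone O=C8–C9=C10–C1=C2, flanked by quaternary C5 and the C3 oxygen, is read as the retron of an intramolecular vinylallene Diels–Alder reaction. Bonds C3–C4 and C5–C10 are cut, so rings A and B form together from the acyclic ynone 24 (through allenyl ketone 25).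
Ynone 24 comes from acid 11 (C4–C8 and C11–C13; C7 set by an Ireland–Claisen chirality transfer that also makes the (E)-C4=C5 dienophile) and the (Z)-enol ester 22 (C9, C10, C1–C3, already carrying the side-chain acyl group from acid 17).
C3, C4 and C5 arise in the key step under the control of C7. The C8 ketone, the dienone and the C3 ester are in place from the start, so there is no redox stretch and no inversion at C3; only two silyl groups are exchanged at the end.

Key step: step 14

Remark: eremophilane numbering is used (ring A: C1–C5 and C10; ring B: C5–C10; C11(=C12)–C13 on C7; methyl groups on C4 and C5); "α" and "β" refer to the face opposite to and the face of the C5 methyl group.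

Step 1
Reactants: 1 2-bromoprop-2-en-1-ol
Product: 2 [(2-bromoprop-2-en-1-yl)oxy](tert-butyl)dimethylsilane
Conditions: t-BuMe2SiCl, imidazole, CH2Cl2, rt
Reagents that add atoms: tert-butyldimethylsilyl chloride CC(C)(C)[Si](C)(C)Cl
Why: Silylation of the primary allylic alcohol protects C13–OH for the halogen–lithium exchange; no stereocentre is involved.

Step 2
Reactants: 2 [(2-bromoprop-2-en-1-yl)oxy](tert-butyl)dimethylsilane; 3 ethyl glyoxylate
Product: 5 ethyl 3-{[(tert-butyldimethylsilyl)oxy]methyl}-2-hydroxybut-3-enoate (racemic), via alkenyllithium 4 (not isolated)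
Conditions: t-BuLi (2 equiv), Et2O, −78 °C; then 3 (freshly distilled), −78 °C; then H2O
Reagents that add atoms: none
Why: Bromine–lithium exchange and 1,2-addition of the alkenyllithium to the aldehyde carbonyl of the glyoxylate, which is far more electrophilic than its ester group, joins C11–C13 to C7–C8; C7 is formed racemic on purpose because step 5 planarizes it.

Step 3
Reactants: 6 3-methylbut-3-en-2-one
Product: 7 (R)-3-methylbut-3-en-2-ol
Conditions: (S)-2-methyl-CBS-oxazaborolidine (10 mol %), BH3·SMe2 (0.6 equiv), THF, −20 °C; then MeOH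
Reagents that add atoms: none
Why: Corey–Bakshi–Shibata reduction: the oxazaborolidine–borane complex binds the ketone with the larger isopropenyl group away from the catalyst and delivers hydride to one face, which should give the (R)-carbinol by analogy with aryl and alkenyl methyl ketones.

Step 4
Reactants: 5 ethyl 3-{[(tert-butyldimethylsilyl)oxy]methyl}-2-hydroxybut-3-enoate; 7 (R)-3-methylbut-3-en-2-ol
Product: 8 (R)-3-methylbut-3-en-2-yl 3-{[(tert-butyldimethylsilyl)oxy]methyl}-2-hydroxybut-3-enoate (both C2 epimers)
Conditions: Ti(OEt)4 (10 mol %), 7 (1.5 equiv), toluene, 85 °C, 4 Å molecular sieves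
Reagents that add atoms: none
Why: Titanate-catalysed transesterification of an α-hydroxy ester exchanges ethanol for the chiral allylic alcohol without touching its stereocentre; the two C2 epimers converge in step 5.

Step 5
Reactants: 8 (R)-3-methylbut-3-en-2-yl 3-{[(tert-butyldimethylsilyl)oxy]methyl}-2-hydroxybut-3-enoate
Product: 11 (2S,4E)-2-{3-[(tert-butyldimethylsilyl)oxy]prop-1-en-2-yl}-4-methyl-2-[(triethylsilyl)oxy]hex-4-enoic acid, via bis-silyl ketene acetal 9 (not isolated), via triethylsilyl ester 10 (not isolated)
Conditions: LiN(i-Pr)2 (2.4 equiv), THF, −78 °C; Et3SiCl (2.6 equiv), Et3N, −78 to 40 °C; then aqueous buffer (pH 5)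
Reagents that add atoms: chlorotriethylsilane CC[Si](Cl)(CC)CC
Why: Ireland–Claisen rearrangement of the chelated dianion: lithium bridges the two oxygens, so the enediolate is silylated as the (Z)-ketene acetal with C11 cis to the allyloxy oxygen, and a chair transition state with the carbinol methyl equatorial transfers (R) at the carbinol to (S) at quaternary C7 while it forms C6–C7 and the (E)-C4=C5 alkene with its two methyl groups cis; the C7 oxygen leaves the step as its triethylsilyl ether and the silyl ester is cleaved on work-up.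

Step 6
Reactants: 12 (R)-2-methylbutanoic acid
Product: 13 (R)-2-methylbutan-1-ol
Conditions: LiAlH4, Et2O, 0 °C to rt; then H2O
Reagents that add atoms: none
Why: Hydride reduction of the carboxylic acid leaves the α-stereocentre untouched.

Step 7
Reactants: 13 (R)-2-methylbutan-1-ol
Product: 15 (E,4R)-2,4-dimethylhex-2-enal, via (R)-2-methylbutanal 14 (not isolated)
Conditions: TEMPO (cat.), KBr (cat.), NaOCl, aq. NaHCO3, CH2Cl2, 0 °C; then Ph3P=C(CH3)CHO, CH2Cl2, 40 °C
Reagents that add atoms: 2-(triphenylphosphoranylidene)propanal CC(C=O)=P(c1ccccc1)(c1ccccc1)c1ccccc1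
Why: Nitroxyl-catalysed hypochlorite oxidation gives the configurationally labile aldehyde, which is used at once in a Wittig reaction with the stabilized formyl ylide to give the (E)-enal.

Step 8
Reactants: 15 (E,4R)-2,4-dimethylhex-2-enal
Product: 16 ethyl (2E,4E,6R)-4,6-dimethylocta-2,4-dienoate
Conditions: Ph3P=CHCO2Et, toluene, 80 °C
Reagents that add atoms: ethyl 2-(triphenylphosphoranylidene)acetate CCOC(=O)C=P(c1ccccc1)(c1ccccc1)c1ccccc1
Why: Wittig reaction with the stabilized ester ylide under neutral conditions extends the enal to the (2E,4E)-dienoate without exposing the γ-stereocentre to base.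

Step 9
Reactants: 16 ethyl (2E,4E,6R)-4,6-dimethylocta-2,4-dienoate
Product: 17 (2E,4E,6R)-4,6-dimethylocta-2,4-dienoic acid
Conditions: LiOH, THF/MeOH/H2O, rt; then aq. HCl
Reagents that add atoms: lithium hydroxide [Li+].[OH-]
Why: Saponification of the ethyl ester; the remote allylic stereocentre is not acidic enough to epimerize.

Step 10
Reactants: 18 ethynylmagnesium bromide; 19 3-bromo-1-(trimethylsilyl)prop-1-yne
Product: 20 trimethyl(penta-1,4-diyn-1-yl)silane
Conditions: CuCl (5 mol %), THF, 0 to 45 °C
Reagents that add atoms: none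
Why: Copper-catalysed coupling of the alkynyl Grignard reagent with the propargylic bromide (substitution at the CH2 group) gives the skipped diyne with one end masked by silicon.

Step 11
Reactants: 17 (2E,4E,6R)-4,6-dimethylocta-2,4-dienoic acid; 20 trimethyl(penta-1,4-diyn-1-yl)silane
Product: 21 (Z)-5-(trimethylsilyl)pent-1-en-4-yn-1-yl (2E,4E,6R)-4,6-dimethylocta-2,4-dienoate
Conditions: Ru(2-methylallyl)2(dppb) (2 mol %; dppb = Ph2P(CH2)4PPh2), 20 (1.5 equiv), toluene, 60 °C
Reagents that add atoms: none
Why: Ruthenium-catalysed anti-Markovnikov addition of a carboxylic acid to a terminal alkyne through a ruthenium vinylidene: the carboxylate adds to the terminal carbon and protonation places oxygen and chain cis, which should give the (Z)-enol ester, while the silylated internal alkyne cannot form a vinylidene and stays.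

Step 12
Reactants: 21 (Z)-5-(trimethylsilyl)pent-1-en-4-yn-1-yl (2E,4E,6R)-4,6-dimethylocta-2,4-dienoate
Product: 22 (Z)-pent-1-en-4-yn-1-yl (2E,4E,6R)-4,6-dimethylocta-2,4-dienoate
Conditions: AgNO3 (10 mol %), acetone/H2O, rt
Reagents that add atoms: none
Why: Silver-catalysed protodesilylation of the alkynylsilane is neutral, so the enol ester, which methanolic carbonate or unbuffered fluoride would cleave, survives.

Step 13
Reactants: 11 (2S,4E)-2-{3-[(tert-butyldimethylsilyl)oxy]prop-1-en-2-yl}-4-methyl-2-[(triethylsilyl)oxy]hex-4-enoic acid; 22 (Z)-pent-1-en-4-yn-1-yl (2E,4E,6R)-4,6-dimethylocta-2,4-dienoate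
Product: 24 (1Z,7S,9E)-7-{3-[(tert-butyldimethylsilyl)oxy]prop-1-en-2-yl}-9-methyl-6-oxo-7-[(triethylsilyl)oxy]undeca-1,9-dien-4-yn-1-yl (2E,4E,6R)-4,6-dimethylocta-2,4-dienoate, via acid chloride 23 (not isolated)
Conditions: 1-chloro-N,N,2-trimethylprop-1-en-1-amine, CH2Cl2, 0 °C; then 22, PdCl2(PPh3)2 (2 mol %), CuI (4 mol %), Et3N (1.5 equiv), THF, rt
Reagents that add atoms: none
Why: The acid chloride is made under neutral conditions with the α-chloroenamine and coupled with the terminal alkyne by palladium/copper catalysis (acyl Sonogashira coupling), which joins C8 to C9 without an organolithium that the enol ester would not tolerate; C7 carries no hydrogen, so neither ketene formation nor epimerization is possible.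

Step 14
Reactants: 24 (1Z,7S,9E)-7-{3-[(tert-butyldimethylsilyl)oxy]prop-1-en-2-yl}-9-methyl-6-oxo-7-[(triethylsilyl)oxy]undeca-1,9-dien-4-yn-1-yl (2E,4E,6R)-4,6-dimethylocta-2,4-dienoate
Product: 26 (3S,4S,5S,7S)-13-[(tert-butyldimethylsilyl)oxy]-8-oxo-7-[(triethylsilyl)oxy]eremophila-1,9,11(12)-trien-3-yl (2E,4E,6R)-4,6-dimethylocta-2,4-dienoate, via allenyl ketone 25 (not isolated)
Conditions: Et3N (2 equiv), toluene (0.01 M), 25 to 80 °C
Reagents that add atoms: none
Why: Triethylamine removes a proton from the doubly activated C1 methylene (γ to the ynone, allylic to the enol ester) and the cumulenolate is reprotonated at C9, after which the vinylallene C3=C2–C1=C10(=C9) undergoes an intramolecular Diels–Alder reaction with the tethered C4=C5 alkene; the closest known reaction type is the tandem base-mediated propargyl-to-allenyl isomerization/intramolecular [4+2] cycloaddition and the intramolecular vinylallene Diels–Alder reaction with unactivated alkenes. Ring A closes as the cycloaddition ring (bonds C3–C4 and C5–C10) and ring B closes at the same time through the tether C6–C7–C8 from the allene terminus C9, whose double bond to C10 becomes the enone of the product. The tether can span the diene only when C6 is exo, so the C5 methyl and, through the (E)-alkene, the C4 methyl are endo and end cis; the (Z)-enol ester holds the C3 oxygen "inside", where only an allene terminus leaves room, and an inside substituent ends trans to the endo methyl groups, which gives the 3α-acyloxy group. Because the substituents of C9 stand perpendicular to the diene plane, each allene epimer exposes one diene face only; the epimers interconvert through the enolate under the base, and the (aS) epimer should cyclize faster because its transition state keeps the large C11 group pseudo-equatorial on the forming ring B and the silyloxy group axial beside the endo C5 methyl, so C7 sets C3, C4 and C5 in a dynamic selection. The step needs the cycloaddition to be slower than allene epimerization, which the trisubstituted dienophile that must form quaternary C5 should secure, and a protected C7 hydroxyl, since a free one would add to the allenyl ketone to give a furanone.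

Step 15
Reactants: 26 (3S,4S,5S,7S)-13-[(tert-butyldimethylsilyl)oxy]-8-oxo-7-[(triethylsilyl)oxy]eremophila-1,9,11(12)-trien-3-yl (2E,4E,6R)-4,6-dimethylocta-2,4-dienoate
Product: 27 (3S,4S,5S,7S)-7,13-dihydroxy-8-oxoeremophila-1,9,11(12)-trien-3-yl (2E,4E,6R)-4,6-dimethylocta-2,4-dienoate
Conditions: HF·pyridine, pyridine, THF, 0 °C to rt
Reagents that add atoms: none
Why: Fluoride cleavage of the tertiary triethylsilyl and the primary tert-butyldimethylsilyl ether under pyridine-buffered, non-basic conditions spares the tertiary α-ketol, the dienone and the C3 ester.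

Step 16
Reactants: 27 (3S,4S,5S,7S)-7,13-dihydroxy-8-oxoeremophila-1,9,11(12)-trien-3-yl (2E,4E,6R)-4,6-dimethylocta-2,4-dienoate
Product: 28 (3S,4S,5S,7S)-13-acetoxy-7-hydroxy-8-oxoeremophila-1,9,11(12)-trien-3-yl (2E,4E,6R)-4,6-dimethylocta-2,4-dienoate (CNP0160850.1)
Conditions: Ac2O (1.1 equiv), 2,4,6-collidine, CH2Cl2, −20 °C
Reagents that add atoms: acetic anhydride CC(=O)OC(C)=O
Why: Chemoselective acylation: the primary allylic C13 hydroxyl should react far faster than the tertiary C7 hydroxyl beside the ketone, so the acetate is placed last without further protection.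

**Compound list**
1 | 2-bromoprop-2-en-1-ol | OCC(Br)=C | starting material
2 | [(2-bromoprop-2-en-1-yl)oxy](tert-butyl)dimethylsilane | C=C(Br)CO[Si](C)(C)C(C)(C)C | intermediate
3 | ethyl glyoxylate (ethyl 2-oxoacetate) | CCOC(=O)C=O | starting material
4 | {3-[(tert-butyldimethylsilyl)oxy]prop-1-en-2-yl}lithium | [Li]C(=C)CO[Si](C)(C)C(C)(C)C | intermediate (not isolated)
5 | ethyl 3-{[(tert-butyldimethylsilyl)oxy]methyl}-2-hydroxybut-3-enoate (racemic) | CCOC(=O)C(O)C(=C)CO[Si](C)(C)C(C)(C)C | intermediate
6 | 3-methylbut-3-en-2-one | CC(=O)C(C)=C | starting material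
7 | (R)-3-methylbut-3-en-2-ol | C[C@@H](O)C(C)=C | intermediate
8 | (R)-3-methylbut-3-en-2-yl 3-{[(tert-butyldimethylsilyl)oxy]methyl}-2-hydroxybut-3-enoate (both C2 epimers) | C=C(C)[C@@H](C)OC(=O)C(O)C(=C)CO[Si](C)(C)C(C)(C)C | intermediate
9 | (Z)-bis(triethylsilyl) ketene acetal of 8 (both oxygens on the double bond silylated) | C=C(C)[C@@H](C)O/C(O[Si](CC)(CC)CC)=C(/O[Si](CC)(CC)CC)C(=C)CO[Si](C)(C)C(C)(C)C | intermediate (not isolated)
10 | triethylsilyl (2S,4E)-2-{3-[(tert-butyldimethylsilyl)oxy]prop-1-en-2-yl}-4-methyl-2-[(triethylsilyl)oxy]hex-4-enoate | C=C(CO[Si](C)(C)C(C)(C)C)[C@](O[Si](CC)(CC)CC)(C(=O)O[Si](CC)(CC)CC)C/C(C)=C/C | intermediate (not isolated)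
11 | (2S,4E)-2-{3-[(tert-butyldimethylsilyl)oxy]prop-1-en-2-yl}-4-methyl-2-[(triethylsilyl)oxy]hex-4-enoic acid | C=C(CO[Si](C)(C)C(C)(C)C)[C@](O[Si](CC)(CC)CC)(C(=O)O)C/C(C)=C/C | intermediate
12 | (R)-2-methylbutanoic acid | CC[C@@H](C)C(=O)O | starting material
13 | (R)-2-methylbutan-1-ol | CC[C@@H](C)CO | intermediate
14 | (R)-2-methylbutanal | CC[C@@H](C)C=O | intermediate (not isolated)
15 | (E,4R)-2,4-dimethylhex-2-enal | CC[C@@H](C)/C=C(\C)C=O | intermediate
16 | ethyl (2E,4E,6R)-4,6-dimethylocta-2,4-dienoate | CCOC(=O)/C=C/C(C)=C/[C@H](C)CC | intermediate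
17 | (2E,4E,6R)-4,6-dimethylocta-2,4-dienoic acid | OC(=O)/C=C/C(C)=C/[C@H](C)CC | intermediate
18 | ethynylmagnesium bromide | C#C[Mg]Br | starting material
19 | 3-bromo-1-(trimethylsilyl)prop-1-yne | BrCC#C[Si](C)(C)C | starting material
20 | trimethyl(penta-1,4-diyn-1-yl)silane | C#CCC#C[Si](C)(C)C | intermediate
21 | (Z)-5-(trimethylsilyl)pent-1-en-4-yn-1-yl (2E,4E,6R)-4,6-dimethylocta-2,4-dienoate | C[Si](C)(C)C#CC/C=C\OC(=O)/C=C/C(C)=C/[C@H](C)CC | intermediate
22 | (Z)-pent-1-en-4-yn-1-yl (2E,4E,6R)-4,6-dimethylocta-2,4-dienoate | C#CC/C=C\OC(=O)/C=C/C(C)=C/[C@H](C)CC | intermediate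
23 | (2S,4E)-2-{3-[(tert-butyldimethylsilyl)oxy]prop-1-en-2-yl}-4-methyl-2-[(triethylsilyl)oxy]hex-4-enoyl chloride | C=C(CO[Si](C)(C)C(C)(C)C)[C@](O[Si](CC)(CC)CC)(C(Cl)=O)C/C(C)=C/C | intermediate (not isolated)
24 | (1Z,7S,9E)-7-{3-[(tert-butyldimethylsilyl)oxy]prop-1-en-2-yl}-9-methyl-6-oxo-7-[(triethylsilyl)oxy]undeca-1,9-dien-4-yn-1-yl (2E,4E,6R)-4,6-dimethylocta-2,4-dienoate | C=C(CO[Si](C)(C)C(C)(C)C)[C@](O[Si](CC)(CC)CC)(C(=O)C#CC/C=C\OC(=O)/C=C/C(C)=C/[C@H](C)CC)C/C(C)=C/C | intermediate (precursor of the key step)
25 | (1Z,7S,9E)-7-{3-[(tert-butyldimethylsilyl)oxy]prop-1-en-2-yl}-9-methyl-6-oxo-7-[(triethylsilyl)oxy]undeca-1,3,4,9-tetraen-1-yl (2E,4E,6R)-4,6-dimethylocta-2,4-dienoate (allenyl ketone; both allene epimers in equilibrium, the (aS) epimer cyclizes) | C=C(CO[Si](C)(C)C(C)(C)C)[C@](O[Si](CC)(CC)CC)(C(=O)C=C=C/C=C\OC(=O)/C=C/C(C)=C/[C@H](C)CC)C/C(C)=C/C | intermediate (not isolated)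
26 | (3S,4S,5S,7S)-13-[(tert-butyldimethylsilyl)oxy]-8-oxo-7-[(triethylsilyl)oxy]eremophila-1,9,11(12)-trien-3-yl (2E,4E,6R)-4,6-dimethylocta-2,4-dienoate | C=C(CO[Si](C)(C)C(C)(C)C)[C@@]1(O[Si](CC)(CC)CC)C[C@]2(C)C(=CC1=O)C=C[C@H](OC(=O)/C=C/C(C)=C/[C@H](C)CC)[C@H]2C | intermediate (product of the key step)
27 | (3S,4S,5S,7S)-7,13-dihydroxy-8-oxoeremophila-1,9,11(12)-trien-3-yl (2E,4E,6R)-4,6-dimethylocta-2,4-dienoate | C=C(CO)[C@@]1(O)C[C@]2(C)C(=CC1=O)C=C[C@H](OC(=O)/C=C/C(C)=C/[C@H](C)CC)[C@H]2C | intermediate
28 | (3S,4S,5S,7S)-13-acetoxy-7-hydroxy-8-oxoeremophila-1,9,11(12)-trien-3-yl (2E,4E,6R)-4,6-dimethylocta-2,4-dienoate (CNP0160850.1) | C=C(COC(C)=O)[C@@]1(O)C[C@]2(C)C(=CC1=O)C=C[C@H](OC(=O)/C=C/C(C)=C/[C@H](C)CC)[C@H]2C | target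

**Step count and risks**
Total step count: 16. Longest linear sequence: 10 steps (steps 6, 7, 8, 9, 11, 12, 13, 14, 15, 16).

The three steps most likely to fail:

1. Step 14 (key step). The two allene epimers may not be funnelled through one of them, either because epimerization through the enolate is slower than cycloaddition or because C7 discriminates weakly, so that both diene faces react and the C3–C5 triad forms as a mixture relative to C7. The extended enolate may also drain into the conjugated enynone.
   Fallback: setting out from ynone 24, the axis would be set by a reagent and frozen before the ring closure instead of being selected during it. Isomerization at low temperature with a chiral bifunctional Brønsted base (a cinchona-derived amine–thiourea; base-catalysed enantioselective proton shifts from alkynyl carbonyl compounds to axially chiral allenes are known) would give the (aS)-allenyl ketone F1. It is configurationally stable once the base is removed on silica. Heating F1 in base-free toluene can then use one diene face only and would rejoin the route at 26.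

2. Step 11. The ruthenium-catalysed addition may lose regio- or stereocontrol (Markovnikov or (E) enol ester), or the alkyne may dimerize.
   Fallback: setting out from diyne 20, the C–O bond would be made by cross-coupling instead of hydro-oxycarbonylation. Rhodium-catalysed trans-hydroboration ([RhCl(cod)]2, P(i-Pr)3, Et3N, pinacolborane) would give the (Z)-alkenylboronate F2. KHF2 would convert it into the potassium trifluoroborate F3. Copper-mediated coupling of F3 with acid 17 under oxygen (CuBr·SMe2, 4-dimethylaminopyridine, 4 Å sieves), which keeps the alkene geometry, would rejoin the route at 21.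

3. Step 13. Acylation at the hindered, α-quaternary acid chloride may be slow, the acyl palladium species may lose CO, or the amine may isomerize the product too early.
   Fallback: setting out from acid chloride 23, the ynone would be made by carbonyl addition and oxidation. Reduction with LiAlH(O-t-Bu)3 at −78 °C would give the aldehyde F4. Zinc-triflate/amine-mediated addition of alkyne 22 (Zn(OTf)2, Et3N, toluene), which tolerates the enol ester, would give the propargylic alcohols F5 (both C6 epimers of the undecadienynyl chain). Dess–Martin oxidation would rejoin the route at 24.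

**Further compounds**
F1 | step 14 | (aS)-allenyl ketone: single axial epimer of 25 | C=C(CO[Si](C)(C)C(C)(C)C)[C@](O[Si](CC)(CC)CC)(C(=O)C([H])=[C@@]=C([H])/C=C\OC(=O)/C=C/C(C)=C/[C@H](C)CC)C/C(C)=C/C
F2 | step 11 | (Z)-4,4,5,5-tetramethyl-2-[5-(trimethylsilyl)pent-1-en-4-yn-1-yl]-1,3,2-dioxaborolane | C[Si](C)(C)C#CC/C=C\B1OC(C)(C)C(C)(C)O1
F3 | step 11 | potassium (Z)-trifluoro[5-(trimethylsilyl)pent-1-en-4-yn-1-yl]borate | C[Si](C)(C)C#CC/C=C\[B-](F)(F)F.[K+]
F4 | step 13 | (2S,4E)-2-{3-[(tert-butyldimethylsilyl)oxy]prop-1-en-2-yl}-4-methyl-2-[(triethylsilyl)oxy]hex-4-enal | C=C(CO[Si](C)(C)C(C)(C)C)[C@](O[Si](CC)(CC)CC)(C=O)C/C(C)=C/C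
F5 | step 13 | (1Z,7S,9E)-7-{3-[(tert-butyldimethylsilyl)oxy]prop-1-en-2-yl}-6-hydroxy-9-methyl-7-[(triethylsilyl)oxy]undeca-1,9-dien-4-yn-1-yl (2E,4E,6R)-4,6-dimethylocta-2,4-dienoate (both C6 epimers) | C=C(CO[Si](C)(C)C(C)(C)C)[C@](O[Si](CC)(CC)CC)(C(O)C#CC/C=C\OC(=O)/C=C/C(C)=C/[C@H](C)CC)C/C(C)=C/C
A1 | direct plan | rac-3-methyl-4-(3-oxopentyl)cyclohex-2-en-1-one | CCC(=O)CCC1CCC(=O)C=C1C
A2 | direct plan | (4S,5R,10R)-4,5-dimethyl-cis-decalin-3,7-dione | O=C1C[C@]2(C)[C@H](CC1)CCC(=O)[C@H]2C
A3 | direct plan | 13-acetoxy-3β,7β-dihydroxyeremophila-1,9,11(12)-trien-8-one | C=C(COC(C)=O)[C@@]1(O)C[C@]2(C)C(=CC1=O)C=C[C@@H](O)[C@H]2C
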